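**Strategy.** The C ring is disconnected at C2–C3. In the pyranone, O1–C2–C3–C4 holds a benzylic C2 that is already half an acetal (O1 plus the trioxygenated B ring) two bonds from the C4 ketone; swapping C3 for oxygen leads back to a 2-aryl-1,3-benzodioxin-4-one and, after carbonyl methylenation, to its 4-methylene enol ether. One catalyst-controlled [1,3] O-to-C shift then turns this racemic acetal into the chroman-4-one, creating the C2–C3 bond, the C ring and the (2S) centre together. The precursor is the fully TBS-protected 6-lavandulyl-4-methylene-2-aryl-4H-1,3-benzodioxine (C2-epimer mixture), whose regiochemistry is fixed by carboxylating ortho to the only free phenol of the A ring.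

Key step: step 11

Abbreviations: TBS = tert-butyldimethylsilyl; Bpin = 4,4,5,5-tetramethyl-1,3,2-dioxaborolan-2-yl; Lav = (2S)-5-methyl-2-(prop-1-en-2-yl)hex-4-en-1-yl, the lavandulyl group as it sits on an arene.

Remark: the side-chain stereocentre keeps the spatial arrangement of (R)-lavandulol in every compound; once CH2–O (or I, Zn) is replaced by CH2–aryl the CIP ranking changes, so the same centre is named S in all aryl compounds.

Remark: the A ring is built from 2-bromoresorcinol so that the oxygen para to the side chain is the only unprotected one when the carboxyl group and the acetal are introduced; this decides 6- against 8-lavandulyl substitution.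

**Step 1**
Reactants: 1 2-bromobenzene-1,3-diol (2-bromoresorcinol)
Product: 2 2-bromo-1,3-bis(TBS-oxy)benzene
Conditions: TBSCl, imidazole, DMF, rt
Reagents that add atoms: tert-butyldimethylsilyl chloride, CC(C)(C)[Si](C)(C)Cl
Why: Imidazole-promoted silyl ether formation on both phenols; the two silyl ethers later block their ortho positions in the C–H borylation.

**Step 2**
Reactants: 2 2-bromo-1,3-bis(TBS-oxy)benzene
Product: 3 2-[4-bromo-3,5-bis(TBS-oxy)phenyl]-4,4,5,5-tetramethyl-1,3,2-dioxaborolane
Conditions: B2pin2, [Ir(OMe)(cod)]2 (cat.), dtbpy (cat.), cyclohexane, 70 °C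
Reagents that add atoms: bis(pinacolato)diboron, CC1(C)OB(OC1(C)C)B1OC(C)(C)C(C)(C)O1
Why: Iridium-catalysed aromatic C–H borylation is sterically governed, so only C5 (the one C–H without an ortho substituent, para to bromine) should react, the C–Br bond is tolerated, and the boron marks the carbon that will carry O1.

**Step 3**
Reactants: 4 (R)-lavandulol
Product: 5 (R)-lavandulyl iodide [(2R)-1-iodo-5-methyl-2-(prop-1-en-2-yl)hex-4-ene]
Conditions: PPh3, I2, imidazole, CH2Cl2, 0 °C → rt, dark
Reagents that add atoms: iodine, II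
Why: Appel-type (Garegg–Samuelsson) iodination is an SN2 displacement at the primary CH2, so the adjacent stereocentre and both alkenes stay untouched.

**Step 4**
Reactants: 5 (R)-lavandulyl iodide; 3 2-[4-bromo-3,5-bis(TBS-oxy)phenyl]-4,4,5,5-tetramethyl-1,3,2-dioxaborolane
Product: 7 2-[3,5-bis(TBS-oxy)-4-Lav-phenyl]-4,4,5,5-tetramethyl-1,3,2-dioxaborolane, via (R)-lavandulylzinc iodide 6 (not isolated)
Conditions: Zn dust, LiCl, THF, 40 °C; then 3, Pd(OAc)2 (cat.), SPhos (cat.), THF, 55 °C
Reagents that add atoms: none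
Why: Negishi sp3–sp2 coupling of a primary alkylzinc made by LiCl-assisted zinc insertion, in which the bulky biaryl phosphine lets palladium enter the di-ortho-substituted C–Br bond and eliminate reductively faster than β-hydride elimination, the stereocentre is not a reacting atom, and the boronic ester does not transmetalate without base.

**Step 5**
Reactants: 7 2-[3,5-bis(TBS-oxy)-4-Lav-phenyl]-4,4,5,5-tetramethyl-1,3,2-dioxaborolane
Product: 9 3,5-bis(TBS-oxy)-4-Lav-phenol, via aryl pinacol borate 8 (not isolated)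
Conditions: N,N-dimethyl-4-toluidine N-oxide, CH2Cl2, rt; aqueous work-up
Reagents that add atoms: N,N-dimethyl-4-toluidine N-oxide, Cc1ccc(cc1)[N+](C)(C)[O-]
Why: Oxidative ipso-hydroxylation of an aryl boronic ester by an amine N-oxide (1,2-aryl shift from boron to oxygen, then hydrolysis of the borate) is neutral and non-electrophilic, so the aryl silyl ethers and both alkenes should survive and the single free phenol is revealed.

**Step 6**
Reactants: 9 3,5-bis(TBS-oxy)-4-Lav-phenol
Product: 10 2-iodo-3,5-bis(TBS-oxy)-4-Lav-phenol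
Conditions: NIS (1.0 equiv), CH2Cl2, −40 → 0 °C, dark
Reagents that add atoms: N-iodosuccinimide, O=C1CCC(=O)N1I
Why: Electrophilic aromatic iodination ortho to the free phenol gives one regioisomer because the para position is blocked and the two ortho positions are equivalent, and the trioxygenated ring should outcompete the alkenes at low temperature.

**Step 7**
Reactants: 10 2-iodo-3,5-bis(TBS-oxy)-4-Lav-phenol
Product: 12 2,4-bis(TBS-oxy)-6-hydroxy-3-Lav-benzoic acid, via ortho-magnesiated chloromagnesium phenoxide 11 (not isolated)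
Conditions: i-PrMgCl·LiCl (2.3 equiv), THF, −20 °C → rt; CO2, −20 °C; aq. NaH2PO4, cold
Reagents that add atoms: carbon dioxide, O=C=O
Why: Deprotonation followed by iodine–magnesium exchange (turbo-Grignard) gives an aryl magnesium species that, unlike the aryllithium, should not suffer O-to-C silyl migration, and its carboxylation puts CO2H ortho to the only free hydroxyl, so that oxygen becomes O1 and the hindered oxygen beside the side chain stays silylated.

**Step 8**
Reactants: 13 2,4,6-trihydroxybenzaldehyde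
Product: 14 2,4,6-tris(TBS-oxy)benzaldehyde
Conditions: TBSCl, imidazole, DMAP (cat.), DMF, rt → 40 °C
Reagents that add atoms: tert-butyldimethylsilyl chloride, CC(C)(C)[Si](C)(C)Cl
Why: Imidazole/DMAP-promoted silylation, which also reaches the two hydrogen-bonded ortho phenols of a salicylaldehyde-type substrate.

**Step 9**
Reactants: 12 2,4-bis(TBS-oxy)-6-hydroxy-3-Lav-benzoic acid; 14 2,4,6-tris(TBS-oxy)benzaldehyde
Product: 16 (2RS)-5,7-bis(TBS-oxy)-6-Lav-2-[2,4,6-tris(TBS-oxy)phenyl]-4H-1,3-benzodioxin-4-one, via bis-trimethylsilyl derivative 15 (not isolated)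
Conditions: HMDS, THF, rt, then evaporation; 14, TMSOTf (cat.), CH2Cl2, −78 °C; Et3N quench
Reagents that add atoms: none
Why: Noyori-type TMSOTf-catalysed acetalisation of a bis-trimethylsilylated hydroxy acid with an aldehyde is aprotic and driven by loss of hexamethyldisiloxane, only the trimethylsilyl ether and ester exchange (the TBS ethers do not), so the acetal uses the oxygen para to the side chain, and C2 forms without control because both epimers are wanted.

**Step 10**
Reactants: 16 (2RS)-5,7-bis(TBS-oxy)-6-Lav-2-[2,4,6-tris(TBS-oxy)phenyl]-4H-1,3-benzodioxin-4-one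
Product: 17 (2RS)-5,7-bis(TBS-oxy)-6-Lav-4-methylidene-2-[2,4,6-tris(TBS-oxy)phenyl]-4H-1,3-benzodioxine
Conditions: Cp2TiMe2, toluene, 65 °C, dark; filtration through basic alumina
Reagents that add atoms: dimethyltitanocene, [CH3-].[CH3-].[Ti+4].c1cc[cH-]c1.c1cc[cH-]c1
Why: Petasis methylenation of the lactone carbonyl by the thermally formed titanium methylidene is non-acidic, so the acetal and silyl ethers should persist, and the hindered side-chain alkenes can at most exchange a methylene degenerately.

**Step 11**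
Reactants: 17 (2RS)-5,7-bis(TBS-oxy)-6-Lav-4-methylidene-2-[2,4,6-tris(TBS-oxy)phenyl]-4H-1,3-benzodioxine
Product: 19 (2S)-5,7-bis(TBS-oxy)-6-Lav-2-[2,4,6-tris(TBS-oxy)phenyl]chroman-4-one, via ring-opened enol silane oxocarbenium ion 18 (not isolated)
Conditions: chiral BINOL-derived imidodiphosphorimidate (IDPi, N-triflyl core, 5 mol%, antipode chosen for 2S), silylated in the flask by allylSiMe3 (10 mol%); toluene, 0.02 M, −78 °C; Et3N quench
Reagents that add atoms: none
Why: Proposed new method: the silylium centre of the chiral ion-pair Lewis acid silylates the enol-ether oxygen O3, C2–O3 ionises to a trimethylsilyl enol ether of the A-ring ketone tethered to an O-aryl oxocarbenium at C2 (stabilised by the three silyloxy groups of the B ring), and the enol carbon then adds to C2 and hands the silyl cation back to the anion, so the acid turns over. The closest known reaction types are the Petasis–Ferrier rearrangement of 4-methylene-1,3-dioxanes to tetrahydropyran-4-ones with aluminium Lewis acids and the addition of enol silanes to oxocarbenium ions from racemic acetals under control of a confined chiral counteranion. The chroman-4-one ring closes by a 6-(enolendo)-endo-trig attack of C3 on the C2=O1 oxocarbenium, which forms the C2–C3 bond. Both C2 epimers of 17 give the same planar cation, so the (2S) centre is set only in the recombination, where the chiral anion paired with the cation shields one face of C2; the sense follows from the catalyst antipode, and the remote side-chain centre should have no influence. The step needs cleavage of C2–O3 and not of C2–O1: silylation at O1 gives an aryl silyl ether and a vinyl oxocarbenium with no carbon nucleophile able to close a ring (the exocyclic CH2 would form a four-membered ring), so that ion pair can only return, whereas the C2–O3 pathway ends irreversibly in the C–C bond. The five non-coordinating silyl ethers leave the two acetal oxygens as the only basic sites, and the tether through the A ring keeps cation and enol silane together.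

**Step 12**
Reactants: 19 (2S)-5,7-bis(TBS-oxy)-6-Lav-2-[2,4,6-tris(TBS-oxy)phenyl]chroman-4-one
Product: 20 (2S)-5,7-dihydroxy-6-[(2S)-5-methyl-2-(prop-1-en-2-yl)hex-4-en-1-yl]-2-(2,4,6-trihydroxyphenyl)chroman-4-one
Conditions: TBAF (6 equiv), AcOH (7 equiv), THF, 0 °C
Reagents that add atoms: none
Why: Fluoride-induced cleavage of the five aryl silyl ethers, where acetic acid keeps phenoxide and enolate concentrations low so the pyranone ring should not open (no C2 epimerisation, no 6-to-8 isomerisation) and no acid strong enough to cyclise a phenol onto the side-chain alkenes is present.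

**Compound list**
1 | 2-bromobenzene-1,3-diol | Oc1cccc(O)c1Br | starting material
2 | 2-bromo-1,3-bis(TBS-oxy)benzene | CC(C)(C)[Si](C)(C)Oc1cccc(O[Si](C)(C)C(C)(C)C)c1Br | intermediate
3 | 2-[4-bromo-3,5-bis(TBS-oxy)phenyl]-4,4,5,5-tetramethyl-1,3,2-dioxaborolane | CC(C)(C)[Si](C)(C)Oc1cc(B2OC(C)(C)C(C)(C)O2)cc(O[Si](C)(C)C(C)(C)C)c1Br | intermediate
4 | (R)-lavandulol, (2R)-5-methyl-2-(prop-1-en-2-yl)hex-4-en-1-ol | C=C(C)[C@@H](CC=C(C)C)CO | starting material
5 | (R)-lavandulyl iodide, (2R)-1-iodo-5-methyl-2-(prop-1-en-2-yl)hex-4-ene | C=C(C)[C@@H](CC=C(C)C)CI | intermediate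
6 | (R)-lavandulylzinc iodide, [(2R)-5-methyl-2-(prop-1-en-2-yl)hex-4-en-1-yl]zinc iodide | C=C(C)[C@@H](CC=C(C)C)C[Zn]I | intermediate
7 | 2-[3,5-bis(TBS-oxy)-4-Lav-phenyl]-4,4,5,5-tetramethyl-1,3,2-dioxaborolane | C=C(C)[C@@H](CC=C(C)C)Cc1c(O[Si](C)(C)C(C)(C)C)cc(B2OC(C)(C)C(C)(C)O2)cc1O[Si](C)(C)C(C)(C)C | intermediate
8 | 2-[3,5-bis(TBS-oxy)-4-Lav-phenoxy]-4,4,5,5-tetramethyl-1,3,2-dioxaborolane (aryl pinacol borate) | C=C(C)[C@@H](CC=C(C)C)Cc1c(O[Si](C)(C)C(C)(C)C)cc(OB2OC(C)(C)C(C)(C)O2)cc1O[Si](C)(C)C(C)(C)C | intermediate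
9 | 3,5-bis(TBS-oxy)-4-Lav-phenol | C=C(C)[C@@H](CC=C(C)C)Cc1c(O[Si](C)(C)C(C)(C)C)cc(O)cc1O[Si](C)(C)C(C)(C)C | intermediate
10 | 2-iodo-3,5-bis(TBS-oxy)-4-Lav-phenol | C=C(C)[C@@H](CC=C(C)C)Cc1c(O[Si](C)(C)C(C)(C)C)cc(O)c(I)c1O[Si](C)(C)C(C)(C)C | intermediate
11 | chloromagnesium 2-(chloromagnesio)-3,5-bis(TBS-oxy)-4-Lav-phenoxide | C=C(C)[C@@H](CC=C(C)C)Cc1c(O[Si](C)(C)C(C)(C)C)cc(O[Mg]Cl)c([Mg]Cl)c1O[Si](C)(C)C(C)(C)C | intermediate
12 | 2,4-bis(TBS-oxy)-6-hydroxy-3-Lav-benzoic acid | C=C(C)[C@@H](CC=C(C)C)Cc1c(O[Si](C)(C)C(C)(C)C)cc(O)c(C(=O)O)c1O[Si](C)(C)C(C)(C)C | intermediate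
13 | 2,4,6-trihydroxybenzaldehyde | O=Cc1c(O)cc(O)cc1O | starting material
14 | 2,4,6-tris(TBS-oxy)benzaldehyde | O=Cc1c(O[Si](C)(C)C(C)(C)C)cc(O[Si](C)(C)C(C)(C)C)cc1O[Si](C)(C)C(C)(C)C | intermediate
15 | trimethylsilyl 2,4-bis(TBS-oxy)-3-Lav-6-(trimethylsilyloxy)benzoate | C=C(C)[C@@H](CC=C(C)C)Cc1c(O[Si](C)(C)C(C)(C)C)cc(O[Si](C)(C)C)c(C(=O)O[Si](C)(C)C)c1O[Si](C)(C)C(C)(C)C | intermediate
16 | (2RS)-5,7-bis(TBS-oxy)-6-Lav-2-[2,4,6-tris(TBS-oxy)phenyl]-4H-1,3-benzodioxin-4-one | C=C(C)[C@@H](CC=C(C)C)Cc1c(O[Si](C)(C)C(C)(C)C)cc2c(c1O[Si](C)(C)C(C)(C)C)C(=O)OC(c1c(O[Si](C)(C)C(C)(C)C)cc(O[Si](C)(C)C(C)(C)C)cc1O[Si](C)(C)C(C)(C)C)O2 | intermediate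
17 | (2RS)-5,7-bis(TBS-oxy)-6-Lav-4-methylidene-2-[2,4,6-tris(TBS-oxy)phenyl]-4H-1,3-benzodioxine | C=C(C)[C@@H](CC=C(C)C)Cc1c(O[Si](C)(C)C(C)(C)C)cc2c(c1O[Si](C)(C)C(C)(C)C)C(=C)OC(c1c(O[Si](C)(C)C(C)(C)C)cc(O[Si](C)(C)C(C)(C)C)cc1O[Si](C)(C)C(C)(C)C)O2 | intermediate
18 | ring-opened cation: O-aryl oxocarbenium at C2 bearing the trimethylsilyl enol ether of the A-ring ketone (paired with the chiral anion) | C=C(C)[C@@H](CC=C(C)C)Cc1c(O[Si](C)(C)C(C)(C)C)cc([O+]=Cc2c(O[Si](C)(C)C(C)(C)C)cc(O[Si](C)(C)C(C)(C)C)cc2O[Si](C)(C)C(C)(C)C)c(C(=C)O[Si](C)(C)C)c1O[Si](C)(C)C(C)(C)C | intermediate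
19 | (2S)-5,7-bis(TBS-oxy)-6-Lav-2-[2,4,6-tris(TBS-oxy)phenyl]chroman-4-one | C=C(C)[C@@H](CC=C(C)C)Cc1c(O[Si](C)(C)C(C)(C)C)cc2c(c1O[Si](C)(C)C(C)(C)C)C(=O)C[C@@H](c1c(O[Si](C)(C)C(C)(C)C)cc(O[Si](C)(C)C(C)(C)C)cc1O[Si](C)(C)C(C)(C)C)O2 | intermediate
20 | (2S)-5,7-dihydroxy-6-[(2S)-5-methyl-2-(prop-1-en-2-yl)hex-4-en-1-yl]-2-(2,4,6-trihydroxyphenyl)chroman-4-one | C=C(C)[C@@H](CC=C(C)C)Cc1c(O)cc2c(c1O)C(=O)C[C@@H](c1c(O)cc(O)cc1O)O2 | target

**Step count.** Total: 12 steps. Longest linear sequence: 10 steps (1, 2, 4, 5, 6, 7, 9, 10, 11, 12).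

**Steps most likely to fail**

1. Step 11 (proposed new method).
   - What may go wrong: poor facial discrimination in the recombination because the bulky silyl ethers keep the chiral anion away from C2; loss of the enol ether by adventitious protonation and hydrolysis; intermolecular Friedel–Crafts capture of the cation; erosion at C2 by reversible re-ionisation of the product. A minor (2R) product would be a diastereomer and should be removable by chromatography.
   - Fallback (known chemistry): it sets out from iodophenol 10 and returns at 19. Iodine–magnesium exchange as in step 7 and trapping with N-methoxy-N-methylacetamide should give the methyl ketone 1-[2,4-bis(TBS-oxy)-6-hydroxy-3-Lav-phenyl]ethan-1-one F1. Pyrrolidine-mediated Kabbe-type condensation of F1 with aldehyde 14 (MeCN, 4 Å sieves, 50 °C) passes through the chalcone, which can close only on the single free phenol, to give the flavanone as the C2-epimer mixture (2RS)-5,7-bis(TBS-oxy)-6-Lav-2-[2,4,6-tris(TBS-oxy)phenyl]chroman-4-one F2. The two epimers are diastereomers and are separated by preparative HPLC; the (2R) epimer is re-equilibrated with DBU and recycled.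

2. Step 9.
   - What may go wrong: incomplete condensation with the hindered, electron-rich aldehyde; Friedel–Crafts attack of the activated aldehyde on the free A-ring position; ionisation and hydrolysis of the acylal on work-up; protodecarboxylation of the acid before it is silylated.
   - Fallback: it sets out from aldehyde 14 and acid 12 and returns at 16. The silyl-driven condensation is replaced by acetal exchange: 14 is converted with trimethyl orthoformate and catalytic PPTS in methanol into 2,4,6-tris(TBS-oxy)benzaldehyde dimethyl acetal F3. F3 is then exchanged with the free hydroxy acid 12 (catalytic PPTS, CH2Cl2, 5 Å sieves to take up methanol).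

3. Step 7.
   - What may go wrong: slow halogen–metal exchange on the very electron-rich ring; migration of a silyl group to the metalated carbon; loss of CO2 from the salicylic acid during acidic work-up.
   - Fallback: it sets out from phenol 9 and returns at 12, and needs no aryl-metal species. Casnati–Skattebøl ortho-formylation (MgCl2, Et3N, paraformaldehyde, THF, reflux) gives 2,4-bis(TBS-oxy)-6-hydroxy-3-Lav-benzaldehyde F4. Pinnick oxidation of F4 (NaClO2, NaH2PO4, large excess of 2-methyl-2-butene, t-BuOH/H2O) gives the acid.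

**Further compounds**
F1 | step 11 | 1-[2,4-bis(TBS-oxy)-6-hydroxy-3-Lav-phenyl]ethan-1-one | C=C(C)[C@@H](CC=C(C)C)Cc1c(O[Si](C)(C)C(C)(C)C)cc(O)c(C(C)=O)c1O[Si](C)(C)C(C)(C)C
F2 | step 11 | (2RS)-5,7-bis(TBS-oxy)-6-Lav-2-[2,4,6-tris(TBS-oxy)phenyl]chroman-4-one (C2-epimer mixture) | C=C(C)[C@@H](CC=C(C)C)Cc1c(O[Si](C)(C)C(C)(C)C)cc2c(c1O[Si](C)(C)C(C)(C)C)C(=O)CC(c1c(O[Si](C)(C)C(C)(C)C)cc(O[Si](C)(C)C(C)(C)C)cc1O[Si](C)(C)C(C)(C)C)O2
F3 | step 9 | 2,4,6-tris(TBS-oxy)benzaldehyde dimethyl acetal | COC(OC)c1c(O[Si](C)(C)C(C)(C)C)cc(O[Si](C)(C)C(C)(C)C)cc1O[Si](C)(C)C(C)(C)C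
F4 | step 7 | 2,4-bis(TBS-oxy)-6-hydroxy-3-Lav-benzaldehyde | C=C(C)[C@@H](CC=C(C)C)Cc1c(O[Si](C)(C)C(C)(C)C)cc(O)c(C=O)c1O[Si](C)(C)C(C)(C)C
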